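**Plan**
Retrosynthesis: the five benzyl-type groups come off first; then the flavanone C4–C4a bond is cut (Friedel–Crafts), then the C2–O1 bond (Mitsunobu), then the flavone pyranone (cyclodehydration, Claisen C–C bond) and last the diaryl ether C–O bond (SNAr).
Feature used: in ring A of the flavanone, O1 on C8a is para to C6, which carries the aryloxy group, and C5/C7 carry identical oxygens. The open precursor is therefore a mirror-symmetric 4-aryloxy-3,5-dibenzyloxyphenyl ether whose two free ortho carbons both become C4a.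
Forward: the symmetric diaryl ether phenol is made from 3,4,5-trihydroxybenzaldehyde and ethyl 4-fluorobenzoate; the flavone pyranone ring is built on it; the chiral C3 acid chain is attached at the phenol oxygen; the flavanone pyranone ring closes last; hydrogenolysis ends the route.
Stereochemistry: the single stereocentre (C2) is set as the (R) carbinol by asymmetric transfer hydrogenation, inverted to (S) in the Mitsunobu step and untouched afterwards.

Key step: step 13

Remark: the descriptor at C2 in the target SMILES is read as (S); benzyl bromide, benzyl chloroformate, mCPBA, tert-butyl diazoacetate and the transfer-hydrogenation catalyst are taken as purchased.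

**Route**

Step 1
Reactants: 1 3,4,5-trihydroxybenzaldehyde
Product: 2 3,4,5-tris(benzyloxy)benzaldehyde
Conditions: BnBr (3.3 equiv), K2CO3, DMF, 60 °C
Reagents that add atoms: benzyl bromide, BrCc1ccccc1
Why: Williamson ether synthesis, in which the three phenoxides formed by K2CO3 in DMF are alkylated by benzyl bromide while the aldehyde is inert.

Step 2
Reactants: 2 3,4,5-tris(benzyloxy)benzaldehyde
Product: 3 3,5-bis(benzyloxy)-4-hydroxybenzaldehyde
Conditions: MgBr2·OEt2 (1.2 equiv), toluene/Et2O, 80 °C; aq. HCl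
Reagents that add atoms: none
Why: Lewis-acid-assisted ether cleavage, in which MgBr2 binds between neighbouring ether oxygens and bromide removes the benzyl group of the central ether, which is twisted out of conjugation and leaves as a phenoxide stabilised by the para formyl group, the same selectivity that turns 3,4,5-trialkoxybenzaldehydes into 4-hydroxy-3,5-dialkoxybenzaldehydes.

Step 3
Reactants: 3 3,5-bis(benzyloxy)-4-hydroxybenzaldehyde; 4 ethyl 4-fluorobenzoate
Product: 5 ethyl 4-[2,6-bis(benzyloxy)-4-formylphenoxy]benzoate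
Conditions: Cs2CO3, DMSO, 120 °C
Reagents that add atoms: none
Why: Nucleophilic aromatic substitution by addition–elimination, in which the cesium phenoxide of 3 adds to the fluorine-bearing carbon, the para ester stabilises the Meisenheimer intermediate and fluoride leaves, the single free hydroxyl of 3 fixing the ether at the central oxygen.

Step 4
Reactants: 5 ethyl 4-[2,6-bis(benzyloxy)-4-formylphenoxy]benzoate
Product: 7 ethyl 4-[2,6-bis(benzyloxy)-4-hydroxyphenoxy]benzoate, via aryl formate 6 (not isolated)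
Conditions: mCPBA, CH2Cl2, 40 °C; then K2CO3 (0.2 equiv), EtOH, rt
Reagents that add atoms: 3-chloroperoxybenzoic acid (mCPBA), OOC(=O)c1cccc(Cl)c1
Why: Dakin-type Baeyer–Villiger oxidation, in which the peracid adds to the aldehyde and the oxygen-rich aryl group migrates to give formate 6, which catalytic ethoxide transesterifies to the phenol while ethanol as solvent leaves the ethyl benzoate unchanged.

Step 5
Reactants: 8 2',4',6'-trihydroxyacetophenone
Product: 9 1-[2,4-bis(benzyloxy)-6-hydroxyphenyl]ethan-1-one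
Conditions: BnBr (2.1 equiv), K2CO3, acetone, reflux
Reagents that add atoms: benzyl bromide, BrCc1ccccc1
Why: Williamson ether synthesis with two equivalents of halide, in which the hydroxyl hydrogen-bonded to the acetyl carbonyl is the least acidic and least nucleophilic and stays free.

Step 6
Reactants: 7 ethyl 4-[2,6-bis(benzyloxy)-4-hydroxyphenoxy]benzoate; 9 1-[2,4-bis(benzyloxy)-6-hydroxyphenyl]ethan-1-one
Product: 10 1-[2,4-bis(benzyloxy)-6-hydroxyphenyl]-3-{4-[2,6-bis(benzyloxy)-4-hydroxyphenoxy]phenyl}propane-1,3-dione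
Conditions: LiN(SiMe3)2 (5 equiv), THF, −78 °C → rt; aq. HCl
Reagents that add atoms: none
Why: Crossed Claisen condensation, in which the lithium enolate of the dianion of 9 adds to the ethyl ester of 7 (held as a spectator phenoxide by the excess base) and loss of ethoxide gives the 1,3-diketone, whose deprotonation drives the reaction.

Step 7
Reactants: 10 1-[2,4-bis(benzyloxy)-6-hydroxyphenyl]-3-{4-[2,6-bis(benzyloxy)-4-hydroxyphenoxy]phenyl}propane-1,3-dione
Product: 11 5,7-bis(benzyloxy)-2-{4-[2,6-bis(benzyloxy)-4-hydroxyphenoxy]phenyl}-4H-chromen-4-one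
Conditions: p-TsOH·H2O (0.2 equiv), toluene, 90 °C
Reagents that add atoms: none
Why: Acid-catalysed cyclodehydration of a 1-(2-hydroxyaryl)-1,3-diketone, the standard flavone closure, in which the ortho hydroxyl adds to the distal carbonyl (6-exo-trig) and water is lost to give the pyranone, catalytic sulfonic acid being mild enough for the benzyl ethers.

Step 8
Reactants: 12 4-hydroxybenzaldehyde
Product: 13 benzyl 4-formylphenyl carbonate
Conditions: CbzCl, K2CO3, acetone, 0 °C → rt
Reagents that add atoms: benzyl chloroformate, O=C(Cl)OCc1ccccc1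
Why: O-acylation of the phenoxide by the chloroformate gives the aryl benzyl carbonate, an electron-withdrawing protecting group that later leaves by hydrogenolysis together with the benzyl ethers.

Step 9
Reactants: 13 benzyl 4-formylphenyl carbonate; 14 tert-butyl diazoacetate
Product: 15 tert-butyl 3-[4-(benzyloxycarbonyloxy)phenyl]-3-oxopropanoate
Conditions: SnCl2 (10 mol %), CH2Cl2, rt
Reagents that add atoms: none
Why: Roskamp reaction, in which SnCl2 activates the aldehyde towards addition of the diazo ester and a 1,2-hydride shift with loss of dinitrogen gives the β-keto ester directly.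

Step 10
Reactants: 15 tert-butyl 3-[4-(benzyloxycarbonyloxy)phenyl]-3-oxopropanoate
Product: 16 tert-butyl (3R)-3-[4-(benzyloxycarbonyloxy)phenyl]-3-hydroxypropanoate
Conditions: RuCl(p-cymene)[(R,R)-TsDPEN] (1 mol %), HCO2H/Et3N (5:2), DMF, 30 °C
Reagents that add atoms: none
Why: Noyori asymmetric transfer hydrogenation, in which the (R,R)-configured ruthenium hydride passes hydride and proton to the aryl ketone through a six-membered outer-sphere transition state organised by the CH/π contact between the p-cymene ligand and the aryl ring, so that hydride reaches the Si face and the catalyst sets the (R) carbinol, as with acetophenones and aryl β-keto esters.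

Step 11
Reactants: 11 5,7-bis(benzyloxy)-2-{4-[2,6-bis(benzyloxy)-4-hydroxyphenoxy]phenyl}-4H-chromen-4-one; 16 tert-butyl (3R)-3-[4-(benzyloxycarbonyloxy)phenyl]-3-hydroxypropanoate
Product: 17 tert-butyl (3S)-3-[4-(benzyloxycarbonyloxy)phenyl]-3-{3,5-bis(benzyloxy)-4-[4-(5,7-bis(benzyloxy)-4-oxo-4H-chromen-2-yl)phenoxy]phenoxy}propanoate
Conditions: PPh3, DIAD, THF, 0 °C → rt
Reagents that add atoms: none
Why: Mitsunobu etherification, in which the phenol protonates the phosphine–azodicarboxylate betaine, the alcohol is activated as its alkoxyphosphonium ion and the phenoxide displaces it by SN2 with inversion, so the (R) carbinol becomes the (S) aryl ether that is C2 of the flavanone, the electron-poor carbonate on ring B holding back ionisation.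

Step 12
Reactants: 17 tert-butyl (3S)-3-[4-(benzyloxycarbonyloxy)phenyl]-3-{3,5-bis(benzyloxy)-4-[4-(5,7-bis(benzyloxy)-4-oxo-4H-chromen-2-yl)phenoxy]phenoxy}propanoate
Product: 18 (3S)-3-[4-(benzyloxycarbonyloxy)phenyl]-3-{3,5-bis(benzyloxy)-4-[4-(5,7-bis(benzyloxy)-4-oxo-4H-chromen-2-yl)phenoxy]phenoxy}propanoic acid
Conditions: TFA/CH2Cl2 (1:4), 0 °C → rt
Reagents that add atoms: none
Why: Acidolysis of the tert-butyl ester by alkyl–oxygen cleavage with loss of 2-methylpropene frees the acid without base, which avoids both E1cB loss of the β-aryloxy group and cleavage of the aryl carbonate.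

Step 13
Reactants: 18 (3S)-3-[4-(benzyloxycarbonyloxy)phenyl]-3-{3,5-bis(benzyloxy)-4-[4-(5,7-bis(benzyloxy)-4-oxo-4H-chromen-2-yl)phenoxy]phenoxy}propanoic acid
Product: 20 benzyl 4-{(2S)-5,7-bis(benzyloxy)-6-[4-(5,7-bis(benzyloxy)-4-oxo-4H-chromen-2-yl)phenoxy]-4-oxo-3,4-dihydro-2H-chromen-2-yl}phenyl carbonate, via mixed trifluoroacetic anhydride 19 (not isolated)
Conditions: TFAA (3 equiv), CH2Cl2, 0 °C → rt
Reagents that add atoms: none
Why: Trifluoroacetic anhydride turns the acid into mixed anhydride 19, an acylium equivalent that attacks the arene carbon ortho to the ether oxygen, and loss of a proton from the Wheland intermediate gives the aryl ketone and the C4–C4a bond. The closest known reaction type is the intramolecular Friedel–Crafts acylation of 3-aryloxypropanoic acids to chroman-4-ones, including 3-aryl-3-aryloxypropanoic acids to 2-arylchroman-4-ones. The pyranone ring closes as a six-membered ring by 6-exo-trig attack of the arene carbon on the acyl carbon, the O1–C2–C3 chain being already in place. No stereocentre is created, and C2 keeps the (S) configuration from step 11 because bond formation occurs at C4 only. The step needs regioselectivity and nucleophilicity, and both come from the substrate: the two free carbons of the attacked ring are related by a mirror plane through O1 and the aryloxy carbon, each is ortho to O1, ortho to one benzyloxy group and para to the other, so one ketone results and no Lewis acid is needed, while the flavone rings are deactivated by their carbonyl. It also needs the benzylic C2–O bond to stay intact under acid, which the electron-withdrawing carbonate on ring B and the low temperature should secure.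

Step 14
Reactants: 20 benzyl 4-{(2S)-5,7-bis(benzyloxy)-6-[4-(5,7-bis(benzyloxy)-4-oxo-4H-chromen-2-yl)phenoxy]-4-oxo-3,4-dihydro-2H-chromen-2-yl}phenyl carbonate
Product: 21 (2S)-6-[4-(5,7-dihydroxy-4-oxo-4H-chromen-2-yl)phenoxy]-5,7-dihydroxy-2-(4-hydroxyphenyl)-2,3-dihydro-4H-chromen-4-one (CNP0206535.1)
Conditions: H2 (1 atm), 10% Pd/C, THF/MeOH, rt
Reagents that add atoms: none
Why: Catalytic hydrogenolysis cleaves the four benzyl aryl ethers and the benzyl carbonate, whose carbonic half-ester loses CO2 to the phenol, under neutral conditions that should leave the flavone C2=C3 bond, both carbonyls and the C2 stereocentre intact if the reaction is stopped after the calculated hydrogen uptake.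

**Compound list**
1 | 3,4,5-trihydroxybenzaldehyde | O=Cc1cc(O)c(O)c(O)c1 | starting material
2 | 3,4,5-tris(benzyloxy)benzaldehyde | O=Cc1cc(OCc2ccccc2)c(OCc2ccccc2)c(OCc2ccccc2)c1 | intermediate
3 | 3,5-bis(benzyloxy)-4-hydroxybenzaldehyde | O=Cc1cc(OCc2ccccc2)c(O)c(OCc2ccccc2)c1 | intermediate
4 | ethyl 4-fluorobenzoate | CCOC(=O)c1ccc(F)cc1 | starting material
5 | ethyl 4-[2,6-bis(benzyloxy)-4-formylphenoxy]benzoate | CCOC(=O)c1ccc(Oc2c(OCc3ccccc3)cc(C=O)cc2OCc2ccccc2)cc1 | intermediate
6 | ethyl 4-[2,6-bis(benzyloxy)-4-(formyloxy)phenoxy]benzoate (not isolated) | CCOC(=O)c1ccc(Oc2c(OCc3ccccc3)cc(OC=O)cc2OCc2ccccc2)cc1 | intermediate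
7 | ethyl 4-[2,6-bis(benzyloxy)-4-hydroxyphenoxy]benzoate | CCOC(=O)c1ccc(Oc2c(OCc3ccccc3)cc(O)cc2OCc2ccccc2)cc1 | intermediate
8 | 2',4',6'-trihydroxyacetophenone | CC(=O)c1c(O)cc(O)cc1O | starting material
9 | 1-[2,4-bis(benzyloxy)-6-hydroxyphenyl]ethan-1-one | CC(=O)c1c(O)cc(OCc2ccccc2)cc1OCc1ccccc1 | intermediate
10 | 1-[2,4-bis(benzyloxy)-6-hydroxyphenyl]-3-{4-[2,6-bis(benzyloxy)-4-hydroxyphenoxy]phenyl}propane-1,3-dione | O=C(CC(=O)c1ccc(Oc2c(OCc3ccccc3)cc(O)cc2OCc2ccccc2)cc1)c1c(O)cc(OCc2ccccc2)cc1OCc1ccccc1 | intermediate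
11 | 5,7-bis(benzyloxy)-2-{4-[2,6-bis(benzyloxy)-4-hydroxyphenoxy]phenyl}-4H-chromen-4-one | Oc1cc(OCc2ccccc2)c(Oc2ccc(-c3cc(=O)c4c(OCc5ccccc5)cc(OCc5ccccc5)cc4o3)cc2)c(OCc2ccccc2)c1 | intermediate
12 | 4-hydroxybenzaldehyde | O=Cc1ccc(O)cc1 | starting material
13 | benzyl 4-formylphenyl carbonate | O=Cc1ccc(OC(=O)OCc2ccccc2)cc1 | intermediate
14 | tert-butyl diazoacetate | CC(C)(C)OC(=O)C=[N+]=[N-] | starting material
15 | tert-butyl 3-[4-(benzyloxycarbonyloxy)phenyl]-3-oxopropanoate | CC(C)(C)OC(=O)CC(=O)c1ccc(OC(=O)OCc2ccccc2)cc1 | intermediate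
16 | tert-butyl (3R)-3-[4-(benzyloxycarbonyloxy)phenyl]-3-hydroxypropanoate | CC(C)(C)OC(=O)C[C@@H](O)c1ccc(OC(=O)OCc2ccccc2)cc1 | intermediate
17 | tert-butyl (3S)-3-[4-(benzyloxycarbonyloxy)phenyl]-3-{3,5-bis(benzyloxy)-4-[4-(5,7-bis(benzyloxy)-4-oxo-4H-chromen-2-yl)phenoxy]phenoxy}propanoate | CC(C)(C)OC(=O)C[C@@H](c1ccc(OC(=O)OCc2ccccc2)cc1)Oc1cc(OCc2ccccc2)c(Oc2ccc(-c3cc(=O)c4c(OCc5ccccc5)cc(OCc5ccccc5)cc4o3)cc2)c(OCc2ccccc2)c1 | intermediate
18 | (3S)-3-[4-(benzyloxycarbonyloxy)phenyl]-3-{3,5-bis(benzyloxy)-4-[4-(5,7-bis(benzyloxy)-4-oxo-4H-chromen-2-yl)phenoxy]phenoxy}propanoic acid | OC(=O)C[C@@H](c1ccc(OC(=O)OCc2ccccc2)cc1)Oc1cc(OCc2ccccc2)c(Oc2ccc(-c3cc(=O)c4c(OCc5ccccc5)cc(OCc5ccccc5)cc4o3)cc2)c(OCc2ccccc2)c1 | intermediate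
19 | mixed anhydride of acid 18 and trifluoroacetic acid, (3S) (not isolated) | O=C(OC(=O)C(F)(F)F)C[C@@H](c1ccc(OC(=O)OCc2ccccc2)cc1)Oc1cc(OCc2ccccc2)c(Oc2ccc(-c3cc(=O)c4c(OCc5ccccc5)cc(OCc5ccccc5)cc4o3)cc2)c(OCc2ccccc2)c1 | intermediate
20 | benzyl 4-{(2S)-5,7-bis(benzyloxy)-6-[4-(5,7-bis(benzyloxy)-4-oxo-4H-chromen-2-yl)phenoxy]-4-oxo-3,4-dihydro-2H-chromen-2-yl}phenyl carbonate | O=C1C[C@@H](c2ccc(OC(=O)OCc3ccccc3)cc2)Oc2cc(OCc3ccccc3)c(Oc3ccc(-c4cc(=O)c5c(OCc6ccccc6)cc(OCc6ccccc6)cc5o4)cc3)c(OCc3ccccc3)c21 | intermediate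
21 | (2S)-6-[4-(5,7-dihydroxy-4-oxo-4H-chromen-2-yl)phenoxy]-5,7-dihydroxy-2-(4-hydroxyphenyl)-2,3-dihydro-4H-chromen-4-one | O=C1C[C@@H](c2ccc(O)cc2)Oc2cc(O)c(Oc3ccc(-c4cc(=O)c5c(O)cc(O)cc5o4)cc3)c(O)c21 | target

**Step count**
Total: 14 steps. Longest linear sequence: 10 steps (steps 1, 2, 3, 4, 6, 7, 11, 12, 13, 14).

**Steps most likely to fail**

Step 13. Acid-promoted heterolysis of the benzylic C2–O bond could compete with acylation, giving loss of the phenol or return with erosion of the (S) configuration, or the ring closure could stall at the anhydride. The fallback closes the pyranone ring at O1–C2 instead, so no acid acts at the benzylic carbon. It sets out from phenol 11. C-acetylation ortho to the hydroxyl (Ac2O, BF3·OEt2, CH2Cl2; one isomer by the same symmetry) should give 1-{2,4-bis(benzyloxy)-3-[4-(5,7-bis(benzyloxy)-4-oxo-4H-chromen-2-yl)phenoxy]-6-hydroxyphenyl}ethan-1-one F1. Claisen–Schmidt condensation with 4-(benzyloxy)benzaldehyde (KOH, EtOH/THF, rt) should give the (E)-2'-hydroxychalcone F2. NaOAc in refluxing EtOH should close it by intramolecular oxa-Michael addition to the racemic pentabenzyl flavanone F3. Preparative HPLC on a chiral stationary phase would deliver the (2S)-pentabenzyl flavanone F4. Hydrogenolysis under the conditions of step 14 comes back to the route at target 21.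

Step 11. The activated β-hydroxy ester could dehydrate to the cinnamate, since the alkoxyphosphonium ion carries acidic α-hydrogens, or substitution could run partly through a benzylic cation and lose enantiomeric purity. The fallback carries the future carboxyl carbon as a vinyl group, so no acidifying ester flanks the carbinol. It sets out from aldehyde 13 and phenol 11. Brown allylation of 13 with (+)-B-allyldiisopinocampheylborane (Et2O, −78 °C, ethanolamine work-up to spare the carbonate) should give benzyl 4-[(1R)-1-hydroxybut-3-en-1-yl]phenyl carbonate F5. Mitsunobu coupling with 11 (PPh3, DIAD, THF) should give the (S)-homoallyl aryl ether F6 with inversion. Oxidative cleavage of the terminal alkene (OsO4 cat., NaIO4, 2,6-lutidine, dioxane/H2O) should give the (S)-β-aryloxy aldehyde F7. Pinnick oxidation (NaClO2, NaH2PO4, 2-methyl-2-butene, t-BuOH/H2O) comes back to the route at acid 18.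

Step 3. Addition of a hindered, weakly nucleophilic phenoxide to a fluoroarene activated only by an ester may be slow, and the aldehyde may degrade at the temperature required. The fallback is a copper-mediated oxidative C–O coupling (Chan–Lam) at room temperature. It sets out from phenol 3, which is coupled with [4-(ethoxycarbonyl)phenyl]boronic acid (Cu(OAc)2, pyridine, 4 Å molecular sieves, CH2Cl2, air), and comes back to the route at ester 5. No further compound arises (F0).

**Further compounds**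
F1 | step 13 | 1-{2,4-bis(benzyloxy)-3-[4-(5,7-bis(benzyloxy)-4-oxo-4H-chromen-2-yl)phenoxy]-6-hydroxyphenyl}ethan-1-one | CC(=O)c1c(O)cc(OCc2ccccc2)c(Oc2ccc(-c3cc(=O)c4c(OCc5ccccc5)cc(OCc5ccccc5)cc4o3)cc2)c1OCc1ccccc1
F2 | step 13 | (E)-1-{2,4-bis(benzyloxy)-3-[4-(5,7-bis(benzyloxy)-4-oxo-4H-chromen-2-yl)phenoxy]-6-hydroxyphenyl}-3-[4-(benzyloxy)phenyl]prop-2-en-1-one | O=C(/C=C/c1ccc(OCc2ccccc2)cc1)c1c(O)cc(OCc2ccccc2)c(Oc2ccc(-c3cc(=O)c4c(OCc5ccccc5)cc(OCc5ccccc5)cc4o3)cc2)c1OCc1ccccc1
F3 | step 13 | racemic 5,7-bis(benzyloxy)-2-[4-(benzyloxy)phenyl]-6-[4-(5,7-bis(benzyloxy)-4-oxo-4H-chromen-2-yl)phenoxy]-2,3-dihydro-4H-chromen-4-one | O=C1CC(c2ccc(OCc3ccccc3)cc2)Oc2cc(OCc3ccccc3)c(Oc3ccc(-c4cc(=O)c5c(OCc6ccccc6)cc(OCc6ccccc6)cc5o4)cc3)c(OCc3ccccc3)c21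
F4 | step 13 | (2S)-5,7-bis(benzyloxy)-2-[4-(benzyloxy)phenyl]-6-[4-(5,7-bis(benzyloxy)-4-oxo-4H-chromen-2-yl)phenoxy]-2,3-dihydro-4H-chromen-4-one | O=C1C[C@@H](c2ccc(OCc3ccccc3)cc2)Oc2cc(OCc3ccccc3)c(Oc3ccc(-c4cc(=O)c5c(OCc6ccccc6)cc(OCc6ccccc6)cc5o4)cc3)c(OCc3ccccc3)c21
F5 | step 11 | benzyl 4-[(1R)-1-hydroxybut-3-en-1-yl]phenyl carbonate | C=CC[C@@H](O)c1ccc(OC(=O)OCc2ccccc2)cc1
F6 | step 11 | benzyl 4-[(1S)-1-{3,5-bis(benzyloxy)-4-[4-(5,7-bis(benzyloxy)-4-oxo-4H-chromen-2-yl)phenoxy]phenoxy}but-3-en-1-yl]phenyl carbonate | C=CC[C@@H](c1ccc(OC(=O)OCc2ccccc2)cc1)Oc1cc(OCc2ccccc2)c(Oc2ccc(-c3cc(=O)c4c(OCc5ccccc5)cc(OCc5ccccc5)cc4o3)cc2)c(OCc2ccccc2)c1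
F7 | step 11 | benzyl 4-[(1S)-1-{3,5-bis(benzyloxy)-4-[4-(5,7-bis(benzyloxy)-4-oxo-4H-chromen-2-yl)phenoxy]phenoxy}-3-oxopropyl]phenyl carbonate | O=CC[C@@H](c1ccc(OC(=O)OCc2ccccc2)cc1)Oc1cc(OCc2ccccc2)c(Oc2ccc(-c3cc(=O)c4c(OCc5ccccc5)cc(OCc5ccccc5)cc4o3)cc2)c(OCc2ccccc2)c1
F0 | step 3 | none | none
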